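## Retrosynthetic overview

1. **Feature.** The ketone on furan C3 carries an aryl ring with an OH ortho to the carbonyl. The chain phenol O – C(ortho) – C(ipso) – C=O – furan C3 – furan C2 is the set O1–C8a–C4a–C4–C3–C2 of a 2,3-diarylchromone cut open at O1–C2. The benzo ring of the benzofuran is the 2'-oxygenated 3-aryl group of that chromone.
2. **Key disconnection.** The furan O1–C2 bond leads back to the 2-anisyl-2'-hydroxyisoflavone 12. Its 2'-phenoxide replaces the chromone oxygen at C2, so the pyranone opens as the furan closes.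
3. **Precursor.** 12 comes from a Suzuki bond C3–C1' between 3-iodoflavone 4 and chalcone boronate 9. One hydrogenation then saturates the enone and frees the 2'-OH.
4. **Fragments.** 4 comes from an acyl Sonogashira coupling and ICl iodocyclisation. 9 comes from benzylation, Claisen–Schmidt condensation and Miyaura borylation.
5. **Ring order.** The pyranone forms in step 2 and the furan forms at its cost in step 8. The four methyl ethers are cleaved last, in step 9.

Key step: step 8

Assumption: 4-hydroxy-3-iodobenzaldehyde 5 is taken as a catalogue compound. The target has no stereocentre, and the only stereochemical element on the way is the E alkene of 8–10, which step 7 erases.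

## Route

Step 1
Reactants: 1 2,4-dimethoxybenzoyl chloride; 2 4-ethynylanisole
Product: 3 1-(2,4-dimethoxyphenyl)-3-(4-methoxyphenyl)prop-2-yn-1-one
Conditions: PdCl2(PPh3)2 (2 mol %), CuI (4 mol %), Et3N, THF, rt
Reagents that add atoms: none
Why: Acyl Sonogashira coupling, in which the acid chloride adds oxidatively to zerovalent palladium and the copper acetylide of 2 delivers the alkynyl group, is a standard route to aryl alkynyl ketones and leaves the methyl ethers untouched.

Step 2
Reactants: 3 1-(2,4-dimethoxyphenyl)-3-(4-methoxyphenyl)prop-2-yn-1-one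
Product: 4 3-iodo-7-methoxy-2-(4-methoxyphenyl)chromen-4-one
Conditions: ICl (1.5 equiv), CH2Cl2, −78 °C to rt; aq. Na2S2O3 quench
Reagents that add atoms: iodine monochloride, ClI
Why: Electrophilic iodocyclisation of a 2-methoxyaryl ynone (6-endo-dig) has ICl activate the alkyne, the ortho-methoxy oxygen attack the anisyl-bearing alkyne carbon that best carries positive charge, and chloride take the methyl group off the oxonium ion, a well-tried route to 3-iodoflavones in which the low temperature protects the electron-rich rings from iodination.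

Step 3
Reactants: 5 4-hydroxy-3-iodobenzaldehyde
Product: 6 4-(benzyloxy)-3-iodobenzaldehyde
Conditions: BnBr, K2CO3, DMF, rt
Reagents that add atoms: benzyl bromide, BrCc1ccccc1
Why: Williamson ether synthesis on an acidic, aldehyde-activated phenol installs a group that survives base and palladium coupling and that hydrogen removes later.

Step 4
Reactants: 6 4-(benzyloxy)-3-iodobenzaldehyde; 7 2,4-dimethoxyacetophenone
Product: 8 (E)-3-[4-(benzyloxy)-3-iodophenyl]-1-(2,4-dimethoxyphenyl)prop-2-en-1-one
Conditions: KOH, EtOH/THF, rt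
Reagents that add atoms: none
Why: Claisen–Schmidt condensation of a methyl ketone with a non-enolisable aldehyde gives the E alkene through E1cB loss of water under thermodynamic control, and the aryl iodide and benzyl ether are inert to hydroxide at room temperature.

Step 5
Reactants: 8 (E)-3-[4-(benzyloxy)-3-iodophenyl]-1-(2,4-dimethoxyphenyl)prop-2-en-1-one
Product: 9 (E)-3-[4-(benzyloxy)-3-(4,4,5,5-tetramethyl-1,3,2-dioxaborolan-2-yl)phenyl]-1-(2,4-dimethoxyphenyl)prop-2-en-1-one
Conditions: B2pin2 (1.2 equiv), PdCl2(dppf) (3 mol %), KOAc (3 equiv), dioxane, 80 °C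
Reagents that add atoms: bis(pinacolato)diboron, CC1(C)OB(OC1(C)C)B1OC(C)(C)C(C)(C)O1
Why: Miyaura borylation works because the aryl iodide adds fast to zerovalent palladium, the weak base KOAc forms the acetato-palladium species that transmetalates with B2pin2 without triggering Suzuki homocoupling, and conjugate borylation of the enone is slow without copper or a protic additive.

Step 6
Reactants: 4 3-iodo-7-methoxy-2-(4-methoxyphenyl)chromen-4-one; 9 (E)-3-[4-(benzyloxy)-3-(4,4,5,5-tetramethyl-1,3,2-dioxaborolan-2-yl)phenyl]-1-(2,4-dimethoxyphenyl)prop-2-en-1-one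
Product: 10 3-[2-(benzyloxy)-5-[(E)-3-(2,4-dimethoxyphenyl)-3-oxoprop-1-enyl]phenyl]-7-methoxy-2-(4-methoxyphenyl)chromen-4-one
Conditions: Pd(OAc)2 (5 mol %), SPhos (10 mol %), K3PO4 (2.5 equiv), toluene/H2O, 85 °C
Reagents that add atoms: none
Why: Suzuki–Miyaura coupling, well known for 3-iodoflavones, succeeds because the C3–I bond of the iodoenone adds readily to zerovalent palladium and the bulky electron-rich biaryl phosphine speeds transmetalation and reductive elimination at the crowded C3–C1' bond, while the benzyl ether keeps the 2'-oxygen silent in the basic medium.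

Step 7
Reactants: 10 3-[2-(benzyloxy)-5-[(E)-3-(2,4-dimethoxyphenyl)-3-oxoprop-1-enyl]phenyl]-7-methoxy-2-(4-methoxyphenyl)chromen-4-one
Product: 12 3-[5-[3-(2,4-dimethoxyphenyl)-3-oxopropyl]-2-hydroxyphenyl]-7-methoxy-2-(4-methoxyphenyl)chromen-4-one, via dihydrochalcone benzyl ether 11 (not isolated)
Conditions: H2 (1 atm), 10 % Pd/C, EtOAc/MeOH, rt, stopped when 11 is consumed
Reagents that add atoms: none
Why: Heterogeneous catalytic hydrogenation saturates the disubstituted enone C=C first (11) and then hydrogenolyses the benzyl ether, whereas the tetrasubstituted vinylogous-ester C2=C3 of the chromone and the donor-substituted aryl ketone are reduced far more slowly, so one operation delivers the free 2'-phenol.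

Step 8
Reactants: 12 3-[5-[3-(2,4-dimethoxyphenyl)-3-oxopropyl]-2-hydroxyphenyl]-7-methoxy-2-(4-methoxyphenyl)chromen-4-one
Product: 14 1-(2,4-dimethoxyphenyl)-3-[3-(2-hydroxy-4-methoxybenzoyl)-2-(4-methoxyphenyl)benzofuran-5-yl]propan-1-one, via ketal enolate 13 (not isolated)
Conditions: K2CO3 (3 equiv), DMF, 90 °C, N2; then 1 M HCl
Reagents that add atoms: none
Why: K2CO3 turns the 2'-OH into a phenoxide that adds to C2, the β-carbon of the vinylogous ester O1–C2=C3–C4=O, giving ketal enolate 13, and 13 collapses by pushing out O1 as a ketone-stabilised phenoxide, so that the furan O–C2 bond is made while the pyranone O1–C2 bond is lost (addition–elimination at a vinylic carbon). The closest known reaction type is the ring-opening/ring-closure of chromones and flavones by nucleophiles that enter at C2, as in the hydrazine route to 3(5)-(2-hydroxyphenyl)pyrazoles, run here with an oxygen nucleophile that is already tethered to C3. The one ring closed, the furan, forms in a 5-endo-trig mode with respect to C2=C3 (the leaving C2–O1 bond lies outside the new ring), a mode that is known to work for ortho-hydroxy-β,β-difluorostyrenes going to 2-fluorobenzofurans and is helped here by the push-pull polarisation of the alkene and by the twist that the C2 anisyl group and the C4 carbonyl force on the 3-aryl ring, which holds the oxygen above the p-lobe of C2. No stereocentre results, because the sp3 ketal carbon of racemic 13 becomes trigonal again. The selectivity needed is anisyl at furan C2 and resorcinyl ketone at C3, and the chromone connectivity fixes it in the direct path, while in a hydroxide-initiated path through the open 1,3-diketone the 2'-oxygen would still choose the anisoyl carbonyl (5-exo-trig, then loss of water) since the resorcinyl carbonyl is by then part of a vinylogous carboxylate. Return to the chromone is held off by the aromaticity gained in the benzofuran, by the lower basicity of the released phenoxide and, after acidification, by the OH···O=C hydrogen bond of the ortho-hydroxy ketone.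

Step 9
Reactants: 14 1-(2,4-dimethoxyphenyl)-3-[3-(2-hydroxy-4-methoxybenzoyl)-2-(4-methoxyphenyl)benzofuran-5-yl]propan-1-one
Product: 15 isolophirone C, 1-(2,4-dihydroxyphenyl)-3-[3-(2,4-dihydroxybenzoyl)-2-(4-hydroxyphenyl)benzofuran-5-yl]propan-1-one
Conditions: BBr3 (12 equiv), CH2Cl2, −78 °C to rt; then ice/H2O
Reagents that add atoms: none
Why: Lewis-acid cleavage of aryl methyl ethers has BBr3 coordinate each ether oxygen and bromide remove the methyl group by SN2 attack, the excess reagent covers the two ketones and the free phenol that also bind boron, and the diaryl ketones, the saturated chain and the acyl-deactivated benzofuran have no bond that this reagent breaks.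

## Compound list

1 | 2,4-dimethoxybenzoyl chloride | COc1ccc(C(Cl)=O)c(OC)c1 | starting material
2 | 4-ethynylanisole | C#Cc1ccc(OC)cc1 | starting material
3 | 1-(2,4-dimethoxyphenyl)-3-(4-methoxyphenyl)prop-2-yn-1-one | COc1ccc(C#CC(=O)c2ccc(OC)cc2OC)cc1 | intermediate
4 | 3-iodo-7-methoxy-2-(4-methoxyphenyl)chromen-4-one | COc1ccc(-c2oc3cc(OC)ccc3c(=O)c2I)cc1 | intermediate
5 | 4-hydroxy-3-iodobenzaldehyde | O=Cc1ccc(O)c(I)c1 | starting material
6 | 4-(benzyloxy)-3-iodobenzaldehyde | O=Cc1ccc(OCc2ccccc2)c(I)c1 | intermediate
7 | 2,4-dimethoxyacetophenone | CC(=O)c1ccc(OC)cc1OC | starting material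
8 | (E)-3-[4-(benzyloxy)-3-iodophenyl]-1-(2,4-dimethoxyphenyl)prop-2-en-1-one | COc1ccc(C(=O)/C=C/c2ccc(OCc3ccccc3)c(I)c2)c(OC)c1 | intermediate
9 | (E)-3-[4-(benzyloxy)-3-(4,4,5,5-tetramethyl-1,3,2-dioxaborolan-2-yl)phenyl]-1-(2,4-dimethoxyphenyl)prop-2-en-1-one | COc1ccc(C(=O)/C=C/c2ccc(OCc3ccccc3)c(B3OC(C)(C)C(C)(C)O3)c2)c(OC)c1 | intermediate
10 | 3-[2-(benzyloxy)-5-[(E)-3-(2,4-dimethoxyphenyl)-3-oxoprop-1-enyl]phenyl]-7-methoxy-2-(4-methoxyphenyl)chromen-4-one | COc1ccc(-c2oc3cc(OC)ccc3c(=O)c2-c2cc(/C=C/C(=O)c3ccc(OC)cc3OC)ccc2OCc2ccccc2)cc1 | intermediate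
11 | 3-[2-(benzyloxy)-5-[3-(2,4-dimethoxyphenyl)-3-oxopropyl]phenyl]-7-methoxy-2-(4-methoxyphenyl)chromen-4-one (dihydrochalcone benzyl ether, not isolated) | COc1ccc(-c2oc3cc(OC)ccc3c(=O)c2-c2cc(CCC(=O)c3ccc(OC)cc3OC)ccc2OCc2ccccc2)cc1 | intermediate
12 | 3-[5-[3-(2,4-dimethoxyphenyl)-3-oxopropyl]-2-hydroxyphenyl]-7-methoxy-2-(4-methoxyphenyl)chromen-4-one | COc1ccc(-c2oc3cc(OC)ccc3c(=O)c2-c2cc(CCC(=O)c3ccc(OC)cc3OC)ccc2O)cc1 | intermediate
13 | potassium enolate of the tetracyclic ketal from addition of the 2'-oxygen to chromone C2 (5a-anisyl-5aH-benzofuro[2,3-b]chromen-11-olate skeleton with the methoxy group and side chain of 12; racemic, transient, not isolated) | COc1ccc(cc1)C12Oc3cc(OC)ccc3C([O-])=C1c1cc(CCC(=O)c3ccc(OC)cc3OC)ccc1O2.[K+] | intermediate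
14 | 1-(2,4-dimethoxyphenyl)-3-[3-(2-hydroxy-4-methoxybenzoyl)-2-(4-methoxyphenyl)benzofuran-5-yl]propan-1-one | COc1ccc(-c2oc3ccc(CCC(=O)c4ccc(OC)cc4OC)cc3c2C(=O)c2ccc(OC)cc2O)cc1 | intermediate
15 | isolophirone C | O=C(CCc1ccc2oc(-c3ccc(O)cc3)c(C(=O)c3ccc(O)cc3O)c2c1)c1ccc(O)cc1O | target

## Step count and risks

Total step count: 9. Longest linear sequence: 7 (steps 3 to 9, from 5).

### Step 8 (ring transformation)

- **What may go wrong.** The phenoxide may fail to reach C2, because the 5-endo approach is strained and the anisyl and 7-methoxy donors lower the electrophilicity of C2. The isoflavone would then simply persist. Water-borne opening of the pyranone may also be followed by retro-Claisen cleavage of the open diketone.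
- **Fallback.** The furan is built first and the ketone is added afterwards, setting out from 5 and 2.
  - Sonogashira coupling with heteroannulation in the same flask (PdCl2(PPh3)2, CuI, Et3N, DMF, 60 °C) should give 2-(4-methoxyphenyl)benzofuran-5-carbaldehyde F1.
  - Claisen–Schmidt condensation with 7 (KOH, EtOH) gives (E)-1-(2,4-dimethoxyphenyl)-3-[2-(4-methoxyphenyl)benzofuran-5-yl]prop-2-en-1-one F2.
  - Hydrogenation of the enone (H2, Pd/C, EtOAc) gives 1-(2,4-dimethoxyphenyl)-3-[2-(4-methoxyphenyl)benzofuran-5-yl]propan-1-one F3.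
  - Friedel–Crafts acylation of the nucleophilic furan C3 with 1 (SnCl4, CH2Cl2, 0 °C) gives 3-[3-(2,4-dimethoxybenzoyl)-2-(4-methoxyphenyl)benzofuran-5-yl]-1-(2,4-dimethoxyphenyl)propan-1-one F4.
  - Under the conditions of step 9, F4 loses its five methyl groups and comes back to the route at 15.

### Step 6 (Suzuki coupling)

- **What may go wrong.** Transmetalation at the boronate flanked by the benzyloxy group may be slow, so protodeboronation and reductive loss of iodine from 4 overtake the coupling. Long heating with base may also start to open the pyranone.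
- **Fallback.** The coupling is run without the protecting group and with a much smaller ortho substituent, setting out from 9.
  - Hydrogenation (H2, Pd/C, EtOAc/MeOH) saturates the enone and removes the benzyl group with the C–B bond intact. It gives 1-(2,4-dimethoxyphenyl)-3-[4-hydroxy-3-(4,4,5,5-tetramethyl-1,3,2-dioxaborolan-2-yl)phenyl]propan-1-one F5.
  - F5 couples with 4 as ortho-hydroxyarylboron reagents are known to do (PdCl2(dppf), K2CO3, DMF/H2O, 80 °C).
  - The fallback comes back at 12, or at 14 if the basic medium already carries the coupled phenoxide through the ring transformation.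

### Step 5 (borylation beside an enone)

- **What may go wrong.** Boryl transfer to the β-carbon of the chalcone, reductive loss of iodine, or coupling of the newly formed boronate with unreacted iodide may erode the conversion.
- **Fallback.** The enone is removed before any boron or palladium chemistry, setting out from 8.
  - Copper hydride conjugate reduction ([(Ph3P)CuH]6 cat., PhSiH3, toluene, rt, aqueous work-up) spares the aryl iodide and the benzyl ether. It gives 3-[4-(benzyloxy)-3-iodophenyl]-1-(2,4-dimethoxyphenyl)propan-1-one F6.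
  - Miyaura borylation under the conditions of step 5 gives 3-[4-(benzyloxy)-3-(4,4,5,5-tetramethyl-1,3,2-dioxaborolan-2-yl)phenyl]-1-(2,4-dimethoxyphenyl)propan-1-one F7.
  - Suzuki coupling of F7 with 4 under the conditions of step 6 comes back to the route at 11, now isolated. Plain hydrogenolysis (H2, Pd/C) converts 11 into 12.

## Further compounds

F1 | step 8 | 2-(4-methoxyphenyl)benzofuran-5-carbaldehyde | COc1ccc(-c2cc3cc(C=O)ccc3o2)cc1
F2 | step 8 | (E)-1-(2,4-dimethoxyphenyl)-3-[2-(4-methoxyphenyl)benzofuran-5-yl]prop-2-en-1-one | COc1ccc(-c2cc3cc(/C=C/C(=O)c4ccc(OC)cc4OC)ccc3o2)cc1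
F3 | step 8 | 1-(2,4-dimethoxyphenyl)-3-[2-(4-methoxyphenyl)benzofuran-5-yl]propan-1-one | COc1ccc(-c2cc3cc(CCC(=O)c4ccc(OC)cc4OC)ccc3o2)cc1
F4 | step 8 | 3-[3-(2,4-dimethoxybenzoyl)-2-(4-methoxyphenyl)benzofuran-5-yl]-1-(2,4-dimethoxyphenyl)propan-1-one | COc1ccc(-c2oc3ccc(CCC(=O)c4ccc(OC)cc4OC)cc3c2C(=O)c2ccc(OC)cc2OC)cc1
F5 | step 6 | 1-(2,4-dimethoxyphenyl)-3-[4-hydroxy-3-(4,4,5,5-tetramethyl-1,3,2-dioxaborolan-2-yl)phenyl]propan-1-one | COc1ccc(C(=O)CCc2ccc(O)c(B3OC(C)(C)C(C)(C)O3)c2)c(OC)c1
F6 | step 5 | 3-[4-(benzyloxy)-3-iodophenyl]-1-(2,4-dimethoxyphenyl)propan-1-one | COc1ccc(C(=O)CCc2ccc(OCc3ccccc3)c(I)c2)c(OC)c1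
F7 | step 5 | 3-[4-(benzyloxy)-3-(4,4,5,5-tetramethyl-1,3,2-dioxaborolan-2-yl)phenyl]-1-(2,4-dimethoxyphenyl)propan-1-one | COc1ccc(C(=O)CCc2ccc(OCc3ccccc3)c(B3OC(C)(C)C(C)(C)O3)c2)c(OC)c1
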